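**Plan**

- Retrosynthesis: the three benzyl ethers and the C5 and C8 O-methyl bonds are cut first. Then follow O1-C8a (ring C), C2-C3 between the ring A and ring B halves, and last the C8-O bond of ring A.
- Enabling feature: on ring A the oxygens at C5 and C8 are para to each other, and C8a is beta to both the C4 carbonyl and C5. Ring A can therefore be taken back to a 2-acyl-1,4-benzoquinone whose free, acyl-activated carbon is C8a.
- Forward, joining: rings A and B are bought as arenes. Ring A gains its C8 oxygen by para-hydroxylation, ring B becomes an acid chloride, and enolate acylation joins them through C2-C3 as a 1,3-diketone.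
- Forward, ring closure: ring A is dehydrogenated to the quinone, and ring C closes last by addition of the diketone enol oxygen to C8a. The hydroxyls released at C5 and C8 are the pair to be methylated; C7, C3' and C5' stay benzylated until the final hydrogenolysis.
- Stereochemistry: the target has no stereocentre and no configurable double bond, so nothing has to be set.

Key step: step 7

Assumption: flavone numbering (O1, C2, C3, C4, C4a, C5 to C8, C8a) is also used for the open-chain precursors, and the 1,3-diketones are drawn in the keto form although they should exist largely as chelated enols.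

**Step 1**
Reactants: 1 1-[4-(benzyloxy)-2-hydroxyphenyl]ethan-1-one
Product: 3 1-[4-(benzyloxy)-2,5-dihydroxyphenyl]ethan-1-one, via potassium aryl sulfate 2 (not isolated)
Conditions: K2S2O8, aq. KOH, pyridine, 0 to 20 °C; acidify to pH 4-5 and extract unreacted 1; then 2 M HCl, 80 °C, Ar
Reagents that add atoms: potassium peroxodisulfate, [K+].[K+].[O-]S(=O)(=O)OOS(=O)(=O)[O-]
Why: In the Elbs persulfate oxidation the phenolate of 1 attacks the peroxide oxygen through its free para carbon (the later C8), as 2-hydroxy-4-alkoxyacetophenones are known to do, and acid hydrolysis of sulfate 2 frees the hydroquinone.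

**Step 2**
Reactants: 4 3,5-dihydroxy-4-methoxybenzoic acid; 5 benzyl bromide
Product: 6 benzyl 3,5-bis(benzyloxy)-4-methoxybenzoate
Conditions: BnBr (3.5 equiv), K2CO3, DMF, 60 °C
Reagents that add atoms: benzyl bromide (5), BrCc1ccccc1
Why: Williamson etherification of both phenols and SN2 esterification of the carboxylate run together in one operation and mask every acidic site of ring B.

**Step 3**
Reactants: 6 benzyl 3,5-bis(benzyloxy)-4-methoxybenzoate
Product: 7 3,5-bis(benzyloxy)-4-methoxybenzoic acid
Conditions: KOH, THF/MeOH/H2O, 60 °C; then aq. HCl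
Reagents that add atoms: potassium hydroxide, [K+].[OH-]
Why: Saponification by acyl-oxygen cleavage removes only the ester benzyl group, since aryl benzyl and methyl ethers are inert to hydroxide.

**Step 4**
Reactants: 7 3,5-bis(benzyloxy)-4-methoxybenzoic acid
Product: 8 3,5-bis(benzyloxy)-4-methoxybenzoyl chloride
Conditions: (COCl)2, cat. DMF, CH2Cl2, 0 °C to rt; evaporate, use crude
Reagents that add atoms: oxalyl chloride, O=C(Cl)C(=O)Cl
Why: Acid chloride formation through the DMF-derived chloroiminium catalyst is mild, gives only volatile by-products and leaves the ethers untouched.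

**Step 5**
Reactants: 3 1-[4-(benzyloxy)-2,5-dihydroxyphenyl]ethan-1-one; 8 3,5-bis(benzyloxy)-4-methoxybenzoyl chloride
Product: 10 1-[4-(benzyloxy)-2,5-dihydroxyphenyl]-3-[3,5-bis(benzyloxy)-4-methoxyphenyl]propane-1,3-dione, via trilithium enolate 9 (not isolated)
Conditions: LiN(SiMe3)2 (4.1 equiv), THF, -78 to -10 °C; 8 (1.0 equiv), -78 °C to rt; ice-cold 1 M HCl
Reagents that add atoms: lithium bis(trimethylsilyl)amide, [Li+].C[Si](C)(C)[N-][Si](C)(C)C (supplies the lithium of 9 only; 10 takes up no reagent atoms)
Why: This Claisen-type C-acylation of the lithium polyanion of a dihydroxyacetophenone forms C2-C3 because the enolate carbon is the most nucleophilic site, the fourth equivalent of base takes up the acidic diketone, and the method is the established direct alternative to a Baker-Venkataraman sequence.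

**Step 6**
Reactants: 10 1-[4-(benzyloxy)-2,5-dihydroxyphenyl]-3-[3,5-bis(benzyloxy)-4-methoxyphenyl]propane-1,3-dione
Product: 11 1-[4-(benzyloxy)-3,6-dioxocyclohexa-1,4-dien-1-yl]-3-[3,5-bis(benzyloxy)-4-methoxyphenyl]propane-1,3-dione
Conditions: DDQ (2,3-dichloro-5,6-dicyano-1,4-benzoquinone, 1.0 equiv), CH2Cl2, 0 °C, 10 min, dark; filter through Celite, evaporate below 20 °C, use at once
Reagents that add atoms: none
Why: Dehydrogenation of a hydroquinone by a quinone of higher potential is fast, neutral and exactly dosed, so the chelated enol and the benzyl ethers are left alone, and, unlike an oxidative demethylation of a dimethyl ether, it passes through no cationic ring A species that the enol oxygen could trap at the oxygen-bearing C5.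

**Step 7**
Reactants: 11 1-[4-(benzyloxy)-3,6-dioxocyclohexa-1,4-dien-1-yl]-3-[3,5-bis(benzyloxy)-4-methoxyphenyl]propane-1,3-dione
Product: 13 7-(benzyloxy)-2-[3,5-bis(benzyloxy)-4-methoxyphenyl]-5,8-dihydroxy-4H-chromen-4-one, via 8aH-keto tautomer 12 (not isolated)
Conditions: 2,6-lutidine (0.2 equiv), degassed CH2Cl2 (0.005 M), -20 °C to rt, Ar, dark
Reagents that add atoms: none
Why: Proposed new method: the hindered weak base, which neither adds to the quinone nor ionises the product, opens the hydrogen-bonded enol chelate of 11, and the enol oxygen on C2 then adds to C8a, the only unsubstituted quinone carbon that is beta to the C4 acyl carbonyl and to the C5 ring carbonyl, which forms O1-C8a and gives adduct 12. Loss of the C8a proton toward the C8 carbonyl aromatises ring A to the 5,8-hydroquinone 13, so the step is a redox-neutral isomerisation driven by aromatisation. The closest known reaction type is the conjugate addition of oxygen, sulfur and nitrogen nucleophiles to C3 of 2-acyl-1,4-benzoquinones with enolisation of the adduct (the Thiele-Winterstein acetoxylation of quinones being the classical oxygen case), whereas the enol oxygen of a 1,3-diketone has not been shown to close a pyranone ring in this way. Ring C closes in the 6-endo-trig mode, because the attacked C4a=C8a bond lies inside the new six-membered ring. The sp3 centre C8a of 12 is erased by the enolisation, so no stereocentre has to be controlled. The selectivity needed is C8a over C6, C4a and the C5 carbonyl: the tether cannot reach C6, whose double bond is also deactivated by the C7 benzyloxy donor, closure at C4a or at the C5 carbonyl is reversible and cannot aromatise, carbon C3 of the diketone could only form a four-membered ring, and high dilution under argon holds back intermolecular C-alkylation and hydrogen exchange between 13 and 11.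

**Step 8**
Reactants: 13 7-(benzyloxy)-2-[3,5-bis(benzyloxy)-4-methoxyphenyl]-5,8-dihydroxy-4H-chromen-4-one
Product: 14 7-(benzyloxy)-2-[3,5-bis(benzyloxy)-4-methoxyphenyl]-5,8-dimethoxy-4H-chromen-4-one
Conditions: Me2SO4 (6 equiv), K2CO3, acetone, reflux, Ar
Reagents that add atoms: dimethyl sulfate, COS(=O)(=O)OC
Why: In this Williamson-type O-methylation the free 8-OH reacts first and the chelated 5-OH follows with excess reagent at reflux, as is usual for 5-hydroxyflavones, while all other oxygens are already blocked.

**Step 9**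
Reactants: 14 7-(benzyloxy)-2-[3,5-bis(benzyloxy)-4-methoxyphenyl]-5,8-dimethoxy-4H-chromen-4-one
Product: 15 2-(3,5-dihydroxy-4-methoxyphenyl)-7-hydroxy-5,8-dimethoxy-4H-chromen-4-one (CNP0218554.0)
Conditions: H2 (1 atm), Pd/C (10 wt % Pd), THF/MeOH, rt
Reagents that add atoms: none
Why: Catalytic hydrogenolysis cleaves the three benzylic C-O bonds and should leave the methyl ethers and the conjugated C2=C3 bond of the flavone intact, as is routine for benzylated flavones at ambient pressure.

**Compound list**

1 | 1-[4-(benzyloxy)-2-hydroxyphenyl]ethan-1-one | CC(=O)c1ccc(OCc2ccccc2)cc1O | starting material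
2 | potassium 4-acetyl-2-(benzyloxy)-5-hydroxyphenyl sulfate | CC(=O)c1cc(OS(=O)(=O)[O-])c(OCc2ccccc2)cc1O.[K+] | intermediate
3 | 1-[4-(benzyloxy)-2,5-dihydroxyphenyl]ethan-1-one | CC(=O)c1cc(O)c(OCc2ccccc2)cc1O | intermediate
4 | 3,5-dihydroxy-4-methoxybenzoic acid | COc1c(O)cc(C(=O)O)cc1O | starting material
5 | benzyl bromide | BrCc1ccccc1 | starting material
6 | benzyl 3,5-bis(benzyloxy)-4-methoxybenzoate | COc1c(OCc2ccccc2)cc(C(=O)OCc2ccccc2)cc1OCc1ccccc1 | intermediate
7 | 3,5-bis(benzyloxy)-4-methoxybenzoic acid | COc1c(OCc2ccccc2)cc(C(=O)O)cc1OCc1ccccc1 | intermediate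
8 | 3,5-bis(benzyloxy)-4-methoxybenzoyl chloride | COc1c(OCc2ccccc2)cc(C(=O)Cl)cc1OCc1ccccc1 | intermediate
9 | trilithium enolate (bis-phenolate, enolate) of 3 | [Li+].[Li+].[Li+].C=C([O-])c1cc([O-])c(OCc2ccccc2)cc1[O-] | intermediate
10 | 1-[4-(benzyloxy)-2,5-dihydroxyphenyl]-3-[3,5-bis(benzyloxy)-4-methoxyphenyl]propane-1,3-dione | O=C(CC(=O)c1cc(OCc2ccccc2)c(OC)c(OCc2ccccc2)c1)c1cc(O)c(OCc2ccccc2)cc1O | intermediate
11 | 1-[4-(benzyloxy)-3,6-dioxocyclohexa-1,4-dien-1-yl]-3-[3,5-bis(benzyloxy)-4-methoxyphenyl]propane-1,3-dione | O=C(CC(=O)c1cc(OCc2ccccc2)c(OC)c(OCc2ccccc2)c1)C1=CC(=O)C(OCc2ccccc2)=CC1=O | intermediate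
12 | 7-(benzyloxy)-2-[3,5-bis(benzyloxy)-4-methoxyphenyl]-5-hydroxy-4H-chromene-4,8(8aH)-dione (racemic, transient) | COc1c(OCc2ccccc2)cc(C2=CC(=O)C3=C(O)C=C(OCc4ccccc4)C(=O)C3O2)cc1OCc1ccccc1 | intermediate
13 | 7-(benzyloxy)-2-[3,5-bis(benzyloxy)-4-methoxyphenyl]-5,8-dihydroxy-4H-chromen-4-one | COc1c(OCc2ccccc2)cc(-c2cc(=O)c3c(O)cc(OCc4ccccc4)c(O)c3o2)cc1OCc1ccccc1 | intermediate
14 | 7-(benzyloxy)-2-[3,5-bis(benzyloxy)-4-methoxyphenyl]-5,8-dimethoxy-4H-chromen-4-one | COc1c(OCc2ccccc2)cc(-c2cc(=O)c3c(OC)cc(OCc4ccccc4)c(OC)c3o2)cc1OCc1ccccc1 | intermediate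
15 | 2-(3,5-dihydroxy-4-methoxyphenyl)-7-hydroxy-5,8-dimethoxy-4H-chromen-4-one | COc1c(O)cc(-c2cc(=O)c3c(OC)cc(O)c(OC)c3o2)cc1O | target

**Step count**

Total step count: 9.
Longest linear sequence: 8 steps (4 to 15 through steps 2, 3, 4, 5, 6, 7, 8 and 9).

**Steps most likely to fail**

Step 7. The ring closure may be too slow. Intermolecular C-alkylation of the quinone by the diketone carbon, or hydrogen transfer from the product hydroquinone to unreacted quinone, would then take over. The fallback uses only known chemistry, closes ring C in the classical way and brings in the C8 oxygen afterwards. It sets out from 5 and 8 and comes back at 13. Commercial 1-(2,4,6-trihydroxyphenyl)ethan-1-one is benzylated at its most acidic 4-OH with 5 (1 equiv, K2CO3, acetone, reflux) to 1-[4-(benzyloxy)-2,6-dihydroxyphenyl]ethan-1-one F1. LiN(SiMe3)2 (4 equiv, THF) converts this into the trilithium enolate F2. Acylation with 8 then gives 1-[4-(benzyloxy)-2,6-dihydroxyphenyl]-3-[3,5-bis(benzyloxy)-4-methoxyphenyl]propane-1,3-dione F3. Cyclodehydration (NaOAc, AcOH, reflux) gives 7-(benzyloxy)-2-[3,5-bis(benzyloxy)-4-methoxyphenyl]-5-hydroxy-4H-chromen-4-one F4. Elbs persulfate oxidation para to the 5-OH (K2S2O8, aq. KOH, pyridine) gives potassium 7-(benzyloxy)-2-[3,5-bis(benzyloxy)-4-methoxyphenyl]-5-hydroxy-4-oxo-4H-chromen-8-yl sulfate F5. Acid hydrolysis of this sulfate delivers 13.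

Step 6. The quinone may close prematurely during the oxidation and then be over-oxidised, or it may decay on concentration. The fallback gives up its isolation and lets all redox states converge. It sets out from 10 and comes back at 13. Compound 10 is stirred with an excess of Ag2O (Na2SO4, CH2Cl2, rt), so that 11 forms and closes in the same flask. The resulting hydroquinone is oxidised on to 7-(benzyloxy)-2-[3,5-bis(benzyloxy)-4-methoxyphenyl]-4H-chromene-4,5,8-trione F6. After filtration, aqueous Na2S2O4 reduces this single quinone to 13.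

Step 1. Conversion of the sparingly soluble phenolate may be low, and the benzyl ether may be partly lost during the hot acid hydrolysis. The fallback buys the C8 oxygen with the arene instead of installing it by C-H oxidation. It sets out from 5 and comes back at 3. Commercial 1-(2,4,5-trihydroxyphenyl)ethan-1-one is mono-benzylated with 5 (1.0 equiv, NaHCO3, cat. NaI, DMF, 40 °C, Ar). The 4-OH should react because it is para to the acetyl group and so the most acidic; the 2-OH is chelated and the 5-OH is only meta-related. No compound outside the list arises on this way (F0).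

**Further compounds**

F1 | step 7 | 1-[4-(benzyloxy)-2,6-dihydroxyphenyl]ethan-1-one | CC(=O)c1c(O)cc(OCc2ccccc2)cc1O
F2 | step 7 | trilithium enolate (bis-phenolate, enolate) of F1 | [Li+].[Li+].[Li+].C=C([O-])c1c([O-])cc(OCc2ccccc2)cc1[O-]
F3 | step 7 | 1-[4-(benzyloxy)-2,6-dihydroxyphenyl]-3-[3,5-bis(benzyloxy)-4-methoxyphenyl]propane-1,3-dione | O=C(CC(=O)c1cc(OCc2ccccc2)c(OC)c(OCc2ccccc2)c1)c1c(O)cc(OCc2ccccc2)cc1O
F4 | step 7 | 7-(benzyloxy)-2-[3,5-bis(benzyloxy)-4-methoxyphenyl]-5-hydroxy-4H-chromen-4-one | COc1c(OCc2ccccc2)cc(-c2cc(=O)c3c(O)cc(OCc4ccccc4)cc3o2)cc1OCc1ccccc1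
F5 | step 7 | potassium 7-(benzyloxy)-2-[3,5-bis(benzyloxy)-4-methoxyphenyl]-5-hydroxy-4-oxo-4H-chromen-8-yl sulfate | COc1c(OCc2ccccc2)cc(-c2cc(=O)c3c(O)cc(OCc4ccccc4)c(OS(=O)(=O)[O-])c3o2)cc1OCc1ccccc1.[K+]
F6 | step 6 | 7-(benzyloxy)-2-[3,5-bis(benzyloxy)-4-methoxyphenyl]-4H-chromene-4,5,8-trione | COc1c(OCc2ccccc2)cc(C2=CC(=O)C3=C(O2)C(=O)C(OCc2ccccc2)=CC3=O)cc1OCc1ccccc1
F0 | step 1 | none | none
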